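**Strategy.** The route rests on disconnecting the interflavan bond between C4 of the upper pyran ring (ring C) and C8 of the lower benzo ring (ring D). C4 is the carbonyl carbon of the chiral-pool flavanone (2S)-liquiritigenin, and C8, flanked by C7–O and C8a–O1, is the position that NBS brominates in benzylated (−)-epigallocatechin. The key step adds the C8 aryllithium of the perbenzylated lower half to the C4 ketone of the dibenzylated flavanone, joining the two C15 halves with complete C8 regiocontrol. Ionic deoxygenation of the carbinol then delivers hydride trans to the C2 aryl group (2,4-cis, 4S), and hydrogenolysis frees all eight hydroxyl groups.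

Key step: step 5

Ring labels: upper unit rings A (benzo), B (4-hydroxyphenyl), C (pyran); lower unit rings D (benzo), E (pyrogallol), F (pyran). The target is (2S,4S) in the upper unit (2,4-cis) and (2R,3R) in the lower unit (2,3-cis, epigallocatechin).

Assumption: commercial (−)-liquiritigenin is the natural (2S)-enantiomer of high enantiomeric purity (to be checked by chiral HPLC before use); the upper-unit configuration derives from it.

**Step 1**
Reactants: 1 (−)-epigallocatechin; 2 benzyl bromide
Product: 3 (2R,3R)-5,7-bis(benzyloxy)-2-[3,4,5-tris(benzyloxy)phenyl]chroman-3-ol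
Conditions: BnBr (5.5 equiv), K2CO3, DMF, 0 °C to rt, argon
Reagents that add atoms: benzyl bromide (compound 2), BrCc1ccccc1
Why: Williamson etherification in which K2CO3 deprotonates only the five phenols, leaving the secondary 3-OH free, while exclusion of oxygen and low temperature protect the pyrogallol ring and the C2 center.

**Step 2**
Reactants: 3 penta-O-benzyl-epigallocatechin; 4 N-bromosuccinimide
Product: 5 (2R,3R)-5,7-bis(benzyloxy)-8-bromo-2-[3,4,5-tris(benzyloxy)phenyl]chroman-3-ol
Conditions: NBS (1.0 equiv), CH2Cl2, −78 °C to rt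
Reagents that add atoms: N-bromosuccinimide (compound 4), O=C1CCC(=O)N1Br
Why: Electrophilic aromatic bromination of the most activated ring (ring D), where C8 (ortho to C7–OBn and O1, para to C5–OBn) is expected to react in preference to C6, as is usual for 5,7-di-O-benzylated flavan-3-ols.

**Step 3**
Reactants: 5 8-bromo-penta-O-benzyl-epigallocatechin; 2 benzyl bromide
Product: 6 (2R,3R)-3,5,7-tris(benzyloxy)-8-bromo-2-[3,4,5-tris(benzyloxy)phenyl]chroman
Conditions: NaH, BnBr, Bu4NI (cat.), DMF, 0 °C to rt
Reagents that add atoms: benzyl bromide (compound 2), BrCc1ccccc1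
Why: Williamson etherification of the secondary alkoxide removes the last acidic proton before metallation, with a group that leaves in the final hydrogenolysis; C3 is not a reacting center.

**Step 4**
Reactants: 7 (2S)-liquiritigenin; 8 benzyl alcohol
Product: 9 (2S)-7-(benzyloxy)-2-[4-(benzyloxy)phenyl]chroman-4-one
Conditions: BnOH, PPh3, DIAD, THF, 0 °C to rt
Reagents that add atoms: benzyl alcohol (compound 8), OCc1ccccc1
Why: Mitsunobu etherification of both phenols avoids carbonate or alkoxide bases, whose phenoxides would open the flavanone by retro-oxa-Michael reaction and erode C2; C2 is untouched.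

**Step 5**
Reactants: 6 8-bromo-hexa-O-benzyl-epigallocatechin; 9 di-O-benzyl-(2S)-liquiritigenin
Product: 11 (2S)-4-aryl-flavan-4-ol adduct (tertiary alcohol; C4 epimers), via C8-aryllithium 10 (not isolated)
Conditions: n-BuLi, THF, −78 °C; then 9 in THF, −78 to −40 °C; aq NH4Cl; chromatography on Et3N-buffered silica
Reagents that add atoms: none
Why: Bromine–lithium exchange on 6 gives the C8 aryllithium 10, which adds to the C4 carbonyl of flavanone 9 in a polar 1,2-addition, the reaction type known for joining C8-metallated benzylated flavan-3-ols to flavan-4-ones. No ring is closed. The only new stereocenter is the C4 carbinol, whose configuration need not be controlled because step 6 ionises it, and C2 of 9 and C2/C3 of 6 are not reacting centers. The step needs regioselectivity for C8 over C6 of ring D, secured by the bromine that step 2 places at C8 (ipso metallation). It also needs addition to win over enolisation of 9, favoured by the low temperature, at which any lithium enolate of 9 should not ring-open and simply returns 9 on quench. The two ortho oxygens (C7–OBn and O1) stabilise the aryllithium, so the exchange should be clean at −78 °C.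

**Step 6**
Reactants: 11 tertiary 4-aryl-flavan-4-ol
Product: 12 (2R,3R)-3,5,7-tris(benzyloxy)-8-[(2S,4S)-7-(benzyloxy)-2-[4-(benzyloxy)phenyl]chroman-4-yl]-2-[3,4,5-tris(benzyloxy)phenyl]chroman
Conditions: Et3SiH, CF3CO2H, CH2Cl2, −40 to −10 °C
Reagents that add atoms: none
Why: Ionic hydrogenation, in which acid ionises the doubly benzylic carbinol to a C4 cation (stabilised by O1, the C7–OBn group and ring D) and the silane delivers hydride axially, trans to the pseudo-equatorial C2 aryl, so that ring D ends equatorial and cis to ring B (4S), which is also the more stable diequatorial isomer.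

**Step 7**
Reactants: 12 octa-O-benzyl dimer
Product: 13 target, (2R,3R)-8-[(2S,4S)-7-hydroxy-2-(4-hydroxyphenyl)chroman-4-yl]-2-(3,4,5-trihydroxyphenyl)chroman-3,5,7-triol
Conditions: H2 (1 atm), Pd(OH)2/C, THF–MeOH, rt
Reagents that add atoms: none
Why: Catalytic hydrogenolysis of the eight benzyl ethers under neutral conditions, which should leave the flavan C2–O1 bonds, the interflavan bond and all four stereocenters untouched.

**Compound list**
1 | (−)-epigallocatechin, (2R,3R)-2-(3,4,5-trihydroxyphenyl)chroman-3,5,7-triol | Oc1cc(O)c2c(c1)O[C@H](c1cc(O)c(O)c(O)c1)[C@H](O)C2 | starting material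
2 | benzyl bromide | BrCc1ccccc1 | starting material
3 | (2R,3R)-5,7-bis(benzyloxy)-2-[3,4,5-tris(benzyloxy)phenyl]chroman-3-ol | c1ccccc1COc1cc(OCc3ccccc3)c2c(c1)O[C@H](c1cc(OCc3ccccc3)c(OCc3ccccc3)c(OCc3ccccc3)c1)[C@H](O)C2 | intermediate
4 | N-bromosuccinimide | O=C1CCC(=O)N1Br | starting material
5 | (2R,3R)-5,7-bis(benzyloxy)-8-bromo-2-[3,4,5-tris(benzyloxy)phenyl]chroman-3-ol | c1ccccc1COc1cc(OCc3ccccc3)c2c(c1Br)O[C@H](c1cc(OCc3ccccc3)c(OCc3ccccc3)c(OCc3ccccc3)c1)[C@H](O)C2 | intermediate
6 | (2R,3R)-3,5,7-tris(benzyloxy)-8-bromo-2-[3,4,5-tris(benzyloxy)phenyl]chroman | c1ccccc1COc1cc(OCc3ccccc3)c2c(c1Br)O[C@H](c1cc(OCc3ccccc3)c(OCc3ccccc3)c(OCc3ccccc3)c1)[C@H](OCc1ccccc1)C2 | intermediate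
7 | (2S)-liquiritigenin, (2S)-7-hydroxy-2-(4-hydroxyphenyl)chroman-4-one | Oc1ccc([C@@H]2CC(=O)c3ccc(O)cc3O2)cc1 | starting material
8 | benzyl alcohol | OCc1ccccc1 | starting material
9 | (2S)-7-(benzyloxy)-2-[4-(benzyloxy)phenyl]chroman-4-one | c1ccccc1COc1ccc([C@@H]2CC(=O)c3ccc(OCc4ccccc4)cc3O2)cc1 | intermediate
10 | [(2R,3R)-3,5,7-tris(benzyloxy)-2-[3,4,5-tris(benzyloxy)phenyl]chroman-8-yl]lithium (not isolated) | [Li]c1c(OCc3ccccc3)cc(OCc3ccccc3)c2c1O[C@H](c1cc(OCc3ccccc3)c(OCc3ccccc3)c(OCc3ccccc3)c1)[C@H](OCc1ccccc1)C2 | intermediate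
11 | (2S)-7-(benzyloxy)-2-[4-(benzyloxy)phenyl]-4-[(2R,3R)-3,5,7-tris(benzyloxy)-2-[3,4,5-tris(benzyloxy)phenyl]chroman-8-yl]chroman-4-ol (C4 configuration not controlled) | c1ccccc1COc1ccc([C@@H]2CC(O)(c3c(OCc5ccccc5)cc(OCc5ccccc5)c4c3O[C@H](c3cc(OCc5ccccc5)c(OCc5ccccc5)c(OCc5ccccc5)c3)[C@H](OCc3ccccc3)C4)c3ccc(OCc4ccccc4)cc3O2)cc1 | intermediate
12 | (2R,3R)-3,5,7-tris(benzyloxy)-8-[(2S,4S)-7-(benzyloxy)-2-[4-(benzyloxy)phenyl]chroman-4-yl]-2-[3,4,5-tris(benzyloxy)phenyl]chroman | c1ccccc1COc1ccc([C@@H]2C[C@H](c3c(OCc5ccccc5)cc(OCc5ccccc5)c4c3O[C@H](c3cc(OCc5ccccc5)c(OCc5ccccc5)c(OCc5ccccc5)c3)[C@H](OCc3ccccc3)C4)c3ccc(OCc4ccccc4)cc3O2)cc1 | intermediate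
13 | (2R,3R)-8-[(2S,4S)-7-hydroxy-2-(4-hydroxyphenyl)chroman-4-yl]-2-(3,4,5-trihydroxyphenyl)chroman-3,5,7-triol | Oc1ccc([C@@H]2C[C@H](c3c(O)cc(O)c4c3O[C@H](c3cc(O)c(O)c(O)c3)[C@H](O)C4)c3ccc(O)cc3O2)cc1 | target

**Step count.** Total: 7 steps. Longest linear sequence: 6 steps (1, 2, 3, 5, 6, 7); step 4 prepares the second fragment.

**Steps most likely to fail**

Step 5 (key step). The hindered, basic aryllithium may remove a C3 proton of 9 (enolisation) faster than it adds to the deactivated C4 carbonyl. That would return debrominated arene and, on warming, ring-opened chalcone. The fallback reverses the order of events to a Friedel–Crafts alkylation and sets out from 9 and 3. NaBH4 (THF–EtOH, 0 °C) should reduce 9 with hydride delivery trans to the C2 aryl to (2S,4S)-7-(benzyloxy)-2-[4-(benzyloxy)phenyl]chroman-4-ol F1. Compound 3 is O-benzylated (NaH, benzyl bromide 2, DMF) to (2R,3R)-3,5,7-tris(benzyloxy)-2-[3,4,5-tris(benzyloxy)phenyl]chroman F2. BF3·OEt2 in CH2Cl2 (−78 to 0 °C) ionises F1 to the C4 cation, which alkylates an excess of F2. This path lacks the cis control of the main route: the C4 epimer and C6-linked regioisomers are expected alongside 12 and must be separated by chromatography. The fallback comes back to the route at 12 and bypasses 11.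

Step 6. Hydride delivery may show poor facial selectivity, or the cation may lose a C3 proton to the 2H-chromene, whose acid-induced C2–O1 ionisation would scramble C2 before C4 is set. Benzyl ethers on ring D may also be lost to acid. The fallback sets out from 11 and avoids acid. Dehydration with methyl N-(triethylammoniosulfonyl)carbamate (THF, rt to 50 °C) should give (2S)-7-(benzyloxy)-2-[4-(benzyloxy)phenyl]-4-[(2R,3R)-3,5,7-tris(benzyloxy)-2-[3,4,5-tris(benzyloxy)phenyl]chroman-8-yl]-2H-chromene F3. Heterogeneous hydrogenation (H2, Pd(OH)2/C, THF–MeOH) should then add hydrogen to C3=C4 from the face opposite the C2 aryl (2,4-cis) and remove all benzyl groups in the same operation. The fallback comes back to the route at 13 and bypasses 12.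

Step 4. Configuration at C2 may erode through phenoxide-triggered reversible ring opening to the chalcone during etherification, or the commercial flavanone may be of insufficient optical purity. The fallback builds C2 by catalysis and sets out from benzyl bromide 2. Commercial 7-hydroxychromone is O-benzylated (K2CO3, acetone, reflux) to 7-(benzyloxy)-4H-chromen-4-one F4. Asymmetric conjugate addition of commercial 4-(benzyloxy)phenylboronic acid then follows (Pd(OCOCF3)2, t-BuPyOx, NH4PF6, H2O, 1,2-dichloroethane, 60 °C). The ligand enantiomer is chosen to deliver the (2S)-flavanone; this is expected to be the (R)-ligand by analogy with cyclic enones and is to be confirmed by correlation with natural material. The fallback comes back to the route at 9.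

**Further compounds**
F1 | step 5 | (2S,4S)-7-(benzyloxy)-2-[4-(benzyloxy)phenyl]chroman-4-ol | c1ccccc1COc1ccc([C@@H]2C[C@H](O)c3ccc(OCc4ccccc4)cc3O2)cc1
F2 | step 5 | (2R,3R)-3,5,7-tris(benzyloxy)-2-[3,4,5-tris(benzyloxy)phenyl]chroman | c1ccccc1COc1cc(OCc3ccccc3)c2c(c1)O[C@H](c1cc(OCc3ccccc3)c(OCc3ccccc3)c(OCc3ccccc3)c1)[C@H](OCc1ccccc1)C2
F3 | step 6 | (2S)-7-(benzyloxy)-2-[4-(benzyloxy)phenyl]-4-[(2R,3R)-3,5,7-tris(benzyloxy)-2-[3,4,5-tris(benzyloxy)phenyl]chroman-8-yl]-2H-chromene | c1ccccc1COc1ccc([C@@H]2C=C(c3c(OCc5ccccc5)cc(OCc5ccccc5)c4c3O[C@H](c3cc(OCc5ccccc5)c(OCc5ccccc5)c(OCc5ccccc5)c3)[C@H](OCc3ccccc3)C4)c3ccc(OCc4ccccc4)cc3O2)cc1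
F4 | step 4 | 7-(benzyloxy)-4H-chromen-4-one | O=c1ccoc2cc(OCc3ccccc3)ccc12
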